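The numbers are made up.

Start with the easy step: each turn of the catalyst Z takes up one D and one G and releases one L, and free Z can then turn L into J.

    D + Z → D.Z (k1 = 11600 L mol⁻¹ min⁻¹)
    G + D.Z ⇌ G.D.Z (K2 = 22.6 L mol⁻¹, k2 = 3640 L mol⁻¹ min⁻¹)
    X ⇌ Z + L (K3 = 0.295 M, k3 = 29.7 min⁻¹)
    G.D.Z ⇌ X (K4 = 1.0, k4 = 71.5 min⁻¹)
    L + Z ⇌ J + Z, rate k5*[Z]*[L] forward; the back reaction follows from the equilibrium constant (K5 = 7.42, k5 = 1590 L mol⁻¹ min⁻¹)

| setting | dawn | midnight | autumn | noon |
|---|---|---|---|---|
| G | 0.080 M | 0.12 M | 0.15 M | 0.25 M |
| D | 0.121 M | 0.121 M | 0.121 M | 0.121 M |
| Z | 0.15 mM | 0.15 mM | 0.15 mM | 0.15 mM |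
| time | 2.0 h | 2.0 h | 2.0 h | 2.0 h |

1. [L] at the end for dawn, midnight, autumn, noon, in this order
2. the shape of the row from first to last (falls, then rises / falls all the way / rises all the way / hardly changes / rises, then falls)

- "hardly changes" means that all values lie within two and a half points (for a concentration: within two and a half percent of the largest)
- run time (dawn): 2.0 h

Which constants must you know well? Take them in turn, for Z going round while G is plentiful. The exit from X, 29.7 min⁻¹, weighs most: together with the step from G.D.Z to X it holds Z bound for a time a = 0.0813 min per turn, and 82.8% of a comes from this exit, so an error in 29.7 min⁻¹ passes almost whole into the time of a turn. The constants of G binding come next. They give Gh = 0.0293 M, the Michaelis constant of this cycle, and a turn lasts a plus a·Gh/G. The wait for D, 7.12 × 10⁻⁴ min, is hardly any of a, so 11600 L mol⁻¹ min⁻¹ barely shifts the time of a turn. It still counts for the row: while D remains, free Z goes as the turning rate divided by 11600 L mol⁻¹ min⁻¹ times [D], and free Z is what makes J. The constants of L ⇌ J enter no turn, but they act on L while the turns run, through that free Z. When the whole D charge has been turned over, L relaxes towards that charge divided by one plus 7.42, which is 0.0144 M.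

Now the number. In autumn G exceeds D, so D is the limiting reagent. Replace the falling G by its mean between start and end, 0.0895 M. A turn then takes 0.108 min, and this gives 87.1 min for the number to carry: the emptying time, the time the Z charge needs to turn over the whole D charge at its mean speed. To check the mean, average the time per turn instead of G. That gives 91.7 min, which is still shorter than the run of 120 min. The spare time is longer than the 3.69 min that L and J need with Z free, so you expect L near 0.0144 M in autumn. In dawn and midnight G is below D, so you expect L to rise between them, standing below the G turned over by the J that free Z has made, and by more in midnight, where the D left over from the charge is smaller than in dawn.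

The forecast gives 0.073 M, 0.079 M, 0.0144 M and 0.0144 M, with the shape "rises, then falls". It says “D runs out after about an hour”, earlier than the 91.7 min reckoned here.

The simulation gives 0.0729 M, 0.0856 M, 0.0149 M and 0.0144 M, so the row rises, then falls, turning at 0.11 M. In autumn D ends at 0% of its charge.

Carry the emptying time to noon, where the mean G is higher: it comes to 75.7 min, shorter than in autumn, and noon ends with D at 0% and G at 51.6% of its charge. The way back from J to L holds up the L that remains at noon. With that way back taken away, [L] at the end of noon stands at 1.05 × 10⁻⁵ M instead of 0.0144 M.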